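The readings were computed with made-up constants, noise included.

The violet run's last reading has E at 0.771 of J and the green run's has it at 0.303, so we first ask how much Q brings E level with J.

common to all: J 0.10 M

| run | Q | remark | time |
|---|---|---|---|
| green | 0.40 equiv | run made earlier |  |
| violet | 0.91 equiv | run made earlier |  |
| Wednesday's | 0.800 equiv |  | 6.0 h |
| Saturday's | 1.20 equiv |  | 6.0 h |

- green (time / h: E / %, J / %): 0.333: 14.6, 86.2; 0.500: 14.8, 83.2; 1.00: 19.0, 82.4; 1.50: 20.9, 76.6; 2.50: 23.8, 74.2; 4.00: 22.6, 74.6
- violet (time / h: E / %, J / %): 0.333: 25.9, 73.5; 0.500: 28.5, 70.2; 1.00: 31.9, 61.9; 1.50: 35.6, 58.6; 2.50: 37.9, 55.0; 4.00: 40.5, 52.5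

(readings scatter by 1 percentage point)



* which of these holds the largest part of the J at the end of Wednesday's (E / J / D / X)
* which of these holds the largest part of the J at the end of Saturday's (E / J / D / X)
* amount of E at the end of Wednesday's, in percent of the J charged

Between those two readings the ratio of E to J climbs by 0.919 per equivalent of Q. Carried straight on, the line reaches unity at 1.16, which we call the crossing charge: our estimate, from these two readings, of the amount of Q at which E draws level with J.

On which side do the two flasks stand? Wednesday's, with 0.800 equiv, lies below the crossing, with a ratio of 0.670, so we expect J ahead. Saturday's, with 1.20 equiv, lies just above it, with a ratio of 1.04. That margin is thin for readings that scatter by 1 percentage point, but the violet readings give a ratio that was still rising, from 0.689 at 2.50 h to 0.771 at 4.00 h, and Wednesday's and Saturday's both run to 6.0 h. So we expect E ahead in Saturday's.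

How much E does Wednesday's hold? J and E together make 93.0% in the violet run's last reading. Giving Wednesday's the same sum, our ratio puts E at 37.3%.

The forecast says J for Wednesday's, E for Saturday's and 38% of E, more than our figure, holding for Saturday's that “E is slightly favoured because the E/J ratio is still rising with Q”.

Wednesday's ends with 38.3% of E.

    J + Q → L + E (k = 0.730 M⁻¹ min⁻¹)
    Q ⇌ Z (K = 1.50, k = 0.290 min⁻¹)
    E + Q → L + D (k = 0.420 M⁻¹ min⁻¹)
    L + Q ⇌ G, settled at all times (K = 1800 M⁻¹)
    D + Q → L + X (k = 0.260 M⁻¹ min⁻¹)

At 6.00 h in Wednesday's, E is still made 2.44 times faster than it is used up, each step taken net. Wednesday's, below the crossing charge of 1.16, has E at 0.714 of J, with 53.6% of J, the largest part. Saturday's, above the crossing, ends with 45.0% of E to 39.4% of J. A neighbour of Wednesday's charged with 2.00 equiv of Q, further past the crossing, ends with 46.2% of E to 20.0% of J.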